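**Retrosynthetic overview**
1. Target 9 comes from its tetrabenzyl ether 8 by global hydrogenolysis.
2. Ring C (the only ring built, formed last) comes from the o-hydroxyaryl 2-hydroxy-1,3-diketone 7 by acid cyclodehydration (O1–C2 bond).
3. Key C2–C3 bond: the acyl-anion (Breslow) equivalent of B-ring aldehyde 6 adds to the aldehyde carbon of A-ring arylglyoxal 5, so two native carbonyl electrophiles are joined.
4. Glyoxal 5 comes from acetophenone 4 by Riley oxidation; 4 comes from phloroacetophenone 1 by dibenzylation, 3,5-dibromination and Cu-mediated double methoxylation.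
5. Rings A and B are bought intact (1 and 6); the symmetric A ring makes the ring closure regiochemically unambiguous.

Assumption: the target is achiral (no stereocentre), so there is no enantiomer to control; the one stereocentre on the route (the carbinol carbon of 7) is racemic and is erased on ring closure.

**Route**

Step 1
Reactants: 1 1-(2,4,6-trihydroxyphenyl)ethanone (2',4',6'-trihydroxyacetophenone, dried monohydrate)
Product: 2 1-[2,4-bis(benzyloxy)-6-hydroxyphenyl]ethanone
Conditions: BnBr (2.05 equiv), K2CO3 (2.2 equiv), DMF, 0 °C to rt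
Reagents that add atoms: benzyl bromide, BrCc1ccccc1
Why: Williamson etherification; the 4-OH and one of the two equivalent ortho-OH groups react, while the remaining ortho-OH is hydrogen-bonded to the ketone and stays free.

Step 2
Reactants: 2 1-[2,4-bis(benzyloxy)-6-hydroxyphenyl]ethanone
Product: 3 1-[2,4-bis(benzyloxy)-3,5-dibromo-6-hydroxyphenyl]ethanone
Conditions: NBS (2.1 equiv), DMF, 0 °C to rt, dark
Reagents that add atoms: N-bromosuccinimide, O=C1CCC(=O)N1Br
Why: Electrophilic aromatic bromination; both remaining ring C–H positions are flanked by two oxygen donors and react far faster than the acetyl α-position under polar, HBr-free conditions.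

Step 3
Reactants: 3 1-[2,4-bis(benzyloxy)-3,5-dibromo-6-hydroxyphenyl]ethanone
Product: 4 1-[2,4-bis(benzyloxy)-6-hydroxy-3,5-dimethoxyphenyl]ethanone
Conditions: NaOMe (10 equiv, 25% in MeOH), CuBr (0.3 equiv), DMF, 110 °C, N2; cold dilute HCl work-up
Reagents that add atoms: sodium methoxide, [Na+].[O-]C
Why: Ullmann-type Cu(I)-catalysed methoxylation of aryl bromides, as in the classical methanolysis of ortho-bromophenols and of 6,8-dibromo-5,7-dihydroxyflavones; benzyl ethers and the ketone (present as phenoxide) are inert to methoxide.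

Step 4
Reactants: 4 1-[2,4-bis(benzyloxy)-6-hydroxy-3,5-dimethoxyphenyl]ethanone
Product: 5 2-[2,4-bis(benzyloxy)-6-hydroxy-3,5-dimethoxyphenyl]-2-oxoacetaldehyde
Conditions: SeO2 (1.5 equiv), 1,4-dioxane/H2O (30:1), 95 °C; filter through Celite; azeotropic drying with PhMe
Reagents that add atoms: selenium dioxide, O=[Se]=O
Why: Riley oxidation of the aryl methyl ketone CH3 to CHO via the enol; the ring carries no C–H, so only the acetyl group is attacked (5 is used directly and may sit partly in its ring-closed lactol tautomer).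

Step 5
Reactants: 5 2-[2,4-bis(benzyloxy)-6-hydroxy-3,5-dimethoxyphenyl]-2-oxoacetaldehyde; 6 3,4-bis(benzyloxy)benzaldehyde
Product: 8 5,7-bis(benzyloxy)-2-[3,4-bis(benzyloxy)phenyl]-3-hydroxy-6,8-dimethoxy-4H-chromen-4-one, via cross-benzoin adduct 7 (not isolated)
Conditions: 6 (1.5 equiv), 2-(pentafluorophenyl)-6,7-dihydro-5H-pyrrolo[2,1-c][1,2,4]triazol-2-ium tetrafluoroborate (15 mol %), i-Pr2NEt (30 mol %), 4 Å MS, CH2Cl2, rt, Ar, slow addition of 5 over 4 h; then solvent switch, TsOH·H2O (0.5 equiv), PhMe, 60 °C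
Reagents that add atoms: none
Why: Proposed new method: the triazolylidene converts aldehyde 6 into its Breslow intermediate (acyl-anion equivalent), which attacks the much more electrophilic, non-enolisable CHO of glyoxal 5 to give the o-hydroxyaryl 2-hydroxy-1,3-diketone 7; slow addition of 5 limits its self-coupling, and the reverse-sense adduct ArA-CO-CO-CH(OH)-ArB is a tautomer of 7 through the common enediol, so both regiochemistries converge; acid then closes the phenol onto the B-ring ketone with loss of water to the flavonol, erasing the racemic carbinol centre of 7; the closest known reactions are the chemoselective NHC cross-benzoin of aryl aldehydes with α-ketoesters and other activated carbonyls, and the acid cyclodehydration of o-hydroxyaryl 2-acyloxy-1,3-diketones in Baker–Venkataraman-type flavonol syntheses.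

Step 6
Reactants: 8 5,7-bis(benzyloxy)-2-[3,4-bis(benzyloxy)phenyl]-3-hydroxy-6,8-dimethoxy-4H-chromen-4-one
Product: 9 3,5,7-trihydroxy-2-(3,4-dihydroxyphenyl)-6,8-dimethoxy-4H-chromen-4-one (3,5,7,3',4'-pentahydroxy-6,8-dimethoxyflavone)
Conditions: H2 (1 atm), 10% Pd/C, THF/MeOH (1:1), rt; filter and concentrate under Ar
Reagents that add atoms: none
Why: Catalytic hydrogenolysis of the four aryl benzyl ethers; the methyl ethers and the tetrasubstituted pyranone C2=C3 bond are untouched at 1 atm and rt.

**Compound list**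
1 | 1-(2,4,6-trihydroxyphenyl)ethanone | CC(=O)c1c(O)cc(O)cc1O | starting material
2 | 1-[2,4-bis(benzyloxy)-6-hydroxyphenyl]ethanone | CC(=O)c1c(O)cc(OCc2ccccc2)cc1OCc1ccccc1 | intermediate
3 | 1-[2,4-bis(benzyloxy)-3,5-dibromo-6-hydroxyphenyl]ethanone | CC(=O)c1c(O)c(Br)c(OCc2ccccc2)c(Br)c1OCc1ccccc1 | intermediate
4 | 1-[2,4-bis(benzyloxy)-6-hydroxy-3,5-dimethoxyphenyl]ethanone | CC(=O)c1c(O)c(OC)c(OCc2ccccc2)c(OC)c1OCc1ccccc1 | intermediate
5 | 2-[2,4-bis(benzyloxy)-6-hydroxy-3,5-dimethoxyphenyl]-2-oxoacetaldehyde | O=CC(=O)c1c(O)c(OC)c(OCc2ccccc2)c(OC)c1OCc1ccccc1 | intermediate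
6 | 3,4-bis(benzyloxy)benzaldehyde | O=Cc1ccc(OCc2ccccc2)c(OCc2ccccc2)c1 | starting material
7 | 1-[2,4-bis(benzyloxy)-6-hydroxy-3,5-dimethoxyphenyl]-3-[3,4-bis(benzyloxy)phenyl]-2-hydroxypropane-1,3-dione (racemic, not isolated) | O=C(c1ccc(OCc2ccccc2)c(OCc2ccccc2)c1)C(O)C(=O)c1c(O)c(OC)c(OCc2ccccc2)c(OC)c1OCc1ccccc1 | intermediate
8 | 5,7-bis(benzyloxy)-2-[3,4-bis(benzyloxy)phenyl]-3-hydroxy-6,8-dimethoxy-4H-chromen-4-one | COc1c(OCc2ccccc2)c(OC)c2oc(-c3ccc(OCc4ccccc4)c(OCc4ccccc4)c3)c(O)c(=O)c2c1OCc1ccccc1 | intermediate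
9 | 3,5,7,3',4'-pentahydroxy-6,8-dimethoxyflavone | COc1c(O)c(OC)c2oc(-c3ccc(O)c(O)c3)c(O)c(=O)c2c1O | target

**Totals**
Total step count: 6. Longest linear sequence: 6 (1 → 2 → 3 → 4 → 5 → 8 → 9; 6 is bought and enters at step 5).

**Three steps most likely to fail, with fallbacks**

Step 5 (carbene cross-benzoin and cyclodehydration). The risks are self-coupling of glyoxal 5, carbene-mediated internal redox of 5 to a mandelic lactone, slow Breslow formation from electron-rich 6, and retro-benzoin or air oxidation of 7. The fallback uses a stoichiometric acyl-anion equivalent; it sets out from 6 (with 5 as partner) and comes back at 8. Aldehyde 6 is thioacetalised with propane-1,3-dithiol (BF3·OEt2, CH2Cl2, rt) to 2-[3,4-bis(benzyloxy)phenyl]-1,3-dithiane F1. F1 is lithiated (n-BuLi, THF, −78 °C) and added to 5 whose phenol has first been deprotonated (NaH, 1 equiv). Attack at the aldehyde gives 1-[2,4-bis(benzyloxy)-6-hydroxy-3,5-dimethoxyphenyl]-2-{2-[3,4-bis(benzyloxy)phenyl]-1,3-dithian-2-yl}-2-hydroxyethanone F2. Dithiane removal (MeI, CaCO3, aq. MeCN, 45 °C) releases 7, which TsOH in PhMe at 60 °C closes to 8.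

Step 3 (double Cu methoxylation of the hindered dibromide). The risks are protodebromination and incomplete substitution of the bromide flanked by two benzyloxy groups. The fallback does the C–O coupling on the unprotected ring, where each bromide sits next to free phenoxides, and benzylates afterwards; it sets out from 1 and comes back at 4. Compound 1 is dibrominated (NBS, 2.1 equiv, MeCN, 0 °C) to 1-(3,5-dibromo-2,4,6-trihydroxyphenyl)ethanone F3. F3 is treated with NaOMe/CuBr in DMF–MeOH at 100 °C under N2 to give 1-(2,4,6-trihydroxy-3,5-dimethoxyphenyl)ethanone F4. F4 is dibenzylated (BnBr 2.05 equiv, K2CO3, DMF, rt) to 4, again leaving the chelated ortho-OH free.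

Step 4 (Riley oxidation). The risks are over-oxidation to the arylglyoxylic acid, oxidation of the free phenol, and selenium residues that poison the carbene and Pd steps. The fallback is α-halogenation followed by Kornblum oxidation; it sets out from 4 and comes back at 5. Ketone 4 is monobrominated at the acetyl carbon (PhNMe3Br3, THF, rt; no ring C–H competes) to 1-[2,4-bis(benzyloxy)-6-hydroxy-3,5-dimethoxyphenyl]-2-bromoethanone F5. F5 is stirred in DMSO at rt without base, so the phenol does not close to a coumaranone, and gives 5.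

**Further compounds**
F1 | step 5 | 2-[3,4-bis(benzyloxy)phenyl]-1,3-dithiane | c1ccc(COc2ccc(C3SCCCS3)cc2OCc2ccccc2)cc1
F2 | step 5 | 1-[2,4-bis(benzyloxy)-6-hydroxy-3,5-dimethoxyphenyl]-2-{2-[3,4-bis(benzyloxy)phenyl]-1,3-dithian-2-yl}-2-hydroxyethanone (racemic) | O=C(C(O)C1(c2ccc(OCc3ccccc3)c(OCc3ccccc3)c2)SCCCS1)c1c(O)c(OC)c(OCc2ccccc2)c(OC)c1OCc1ccccc1
F3 | step 3 | 1-(3,5-dibromo-2,4,6-trihydroxyphenyl)ethanone | CC(=O)c1c(O)c(Br)c(O)c(Br)c1O
F4 | step 3 | 1-(2,4,6-trihydroxy-3,5-dimethoxyphenyl)ethanone | CC(=O)c1c(O)c(OC)c(O)c(OC)c1O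
F5 | step 4 | 1-[2,4-bis(benzyloxy)-6-hydroxy-3,5-dimethoxyphenyl]-2-bromoethanone | O=C(CBr)c1c(O)c(OC)c(OCc2ccccc2)c(OC)c1OCc1ccccc1
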